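**Assumption:** the target has no stereocentres and no E/Z-stereogenic alkene, so it is achiral; "single enantiomer" is taken to mean the compound exactly as drawn (diketo form, which exists largely as the chelated enol).

## Retrosynthetic overview

1. Target ⇒ (desilylation) TBS-protected β-diketone ⇒ C–C bond between the central CH2 and the prenylaryl carbonyl, formed by C-aroylation of a ketone dianion (one-pot Baker–Venkataraman-type Claisen).
2. Nucleophile: 6-acetyl-7-hydroxy-2,2-dimethyl-2H-chromene (16 heavy atoms). Electrophile: 4-silyloxy-3-prenylbenzoyl chloride (14 heavy atoms without the silyl group).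
3. Chromene ketone ⇐ DDQ dehydrogenation ⇐ C6 acetylation of 2,2-dimethylchroman-7-ol ⇐ chromanone from resorcinol + 3-methylbut-2-enoic acid.
4. Acid chloride ⇐ carboxylation of the aryllithium from TBS-protected 4-bromo-2-prenylphenol ⇐ ortho C-prenylation of 4-bromophenol.
5. Ring order: the only ring built is the pyran (step 1, as a chromanone), adjusted to chroman and then 2H-chromene before the coupling; both benzene rings are purchased.

## Route

### Branch A – chromene methyl ketone

**Step 1**
Reactants: 1 resorcinol; 2 3-methylbut-2-enoic acid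
Product: 3, 7-hydroxy-2,2-dimethylchroman-4-one
Conditions: MeSO3H, P2O5 (Eaton's reagent), 70 °C
Reagents that add atoms: 3-methylbut-2-enoic acid (2), CC(C)=CC(=O)O
Why: Friedel–Crafts acylation para to one OH followed by intramolecular oxa-Michael addition of the ortho OH onto the enone closes the 2,2-dimethylpyranone ring with the 7-hydroxy pattern.

**Step 2**
Reactants: 3
Product: 4, 2,2-dimethylchroman-7-ol
Conditions: Zn(Hg), conc. HCl, EtOH/toluene, reflux
Reagents that add atoms: none
Why: Clemmensen reduction removes the electron-rich aryl ketone as CH2; the phenol and the cyclic ether are inert.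

**Step 3**
Reactants: 4
Product: 5, 1-(7-hydroxy-2,2-dimethylchroman-6-yl)ethan-1-one
Conditions: AcOH, BF3·OEt2, 90 °C; then aq. NaOAc
Reagents that add atoms: acetic acid, CC(=O)O
Why: Friedel–Crafts (Nencki-type) acetylation goes to C6, which is ortho to the OH, para to the ring oxygen and unhindered (C8 is flanked by two oxygens), and the product is trapped as the chelated o-hydroxyketone BF2 complex.

**Step 4**
Reactants: 5
Product: 6, 1-(7-hydroxy-2,2-dimethyl-2H-chromen-6-yl)ethan-1-one
Conditions: DDQ (1.3 equiv), 1,4-dioxane, reflux
Reagents that add atoms: none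
Why: DDQ dehydrogenation by hydride abstraction at benzylic C4 (cation stabilised by the para OH and ortho ring oxygen) and loss of H from C3 gives the 3,4-alkene; the chelated phenol resists oxidation.

### Branch B – prenylated aroyl chloride

**Step 5**
Reactants: 7 4-bromophenol; 8 prenyl bromide (1-bromo-3-methylbut-2-ene)
Product: 9, 4-bromo-2-(3-methylbut-2-en-1-yl)phenol
Conditions: NaH, toluene, 0 °C → rt; then 8, rt
Reagents that add atoms: prenyl bromide (8), CC(C)=CCBr
Why: The tightly ion-paired sodium phenoxide in a non-polar solvent is alkylated at the ortho carbon (SN2, linear prenyl), and the para position is blocked by Br.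

**Step 6**
Reactants: 9
Product: 10, [4-bromo-2-(3-methylbut-2-en-1-yl)phenoxy](tert-butyl)dimethylsilane
Conditions: TBSCl, imidazole, DMF, rt
Reagents that add atoms: TBSCl, CC(C)(C)[Si](C)(C)Cl
Why: Standard phenol silylation; it masks the acidic OH for the organolithium and enolate steps and is later removable without acid.

**Step 7**
Reactants: 10
Product: 11, 4-[(tert-butyldimethylsilyl)oxy]-3-(3-methylbut-2-en-1-yl)benzoic acid
Conditions: n-BuLi, THF, −78 °C; then CO2; aq. citric acid work-up
Reagents that add atoms: carbon dioxide, O=C=O
Why: Br–Li exchange at −78 °C is much faster than benzylic/allylic deprotonation, and carboxylation of the aryllithium gives the acid; the para silyl ether cannot undergo a retro-Brook shift.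

**Step 8**
Reactants: 11
Product: 12, 4-[(tert-butyldimethylsilyl)oxy]-3-(3-methylbut-2-en-1-yl)benzoyl chloride
Conditions: 1-chloro-N,N,2-trimethylprop-1-en-1-amine (Ghosez reagent), CH2Cl2, 0 °C → rt; concentrate, use crude
Reagents that add atoms: Ghosez reagent, CC(C)=C(Cl)N(C)C (supplies Cl)
Why: Neutral acid chloride formation with no HCl released, so the prenyl alkene is not hydrochlorinated and the aryl silyl ether is not cleaved.

### Coupling and end game

**Step 9**
Reactants: 6 chromene methyl ketone; 12 aroyl chloride
Product: 13, 1-{4-[(tert-butyldimethylsilyl)oxy]-3-(3-methylbut-2-en-1-yl)phenyl}-3-(7-hydroxy-2,2-dimethyl-2H-chromen-6-yl)propane-1,3-dione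
Conditions: 6, LiHMDS (3.1 equiv), THF, −78 → −10 °C; then 12, −78 °C → rt; aq. NH4Cl
Reagents that add atoms: none beyond reactants 6 and 12
Why: Crossed Claisen C-aroylation of the lithium phenoxide–enolate dianion (one-pot Baker–Venkataraman variant); any O-aroyl ester formed rearranges under the excess base to the same β-diketone, and the third equivalent of base deprotonates the product to prevent over-acylation.

**Step 10**
Reactants: 13
Product: 14, Glyinflanin C
Conditions: TBAF, AcOH (1:1), THF, 0 °C; pH 5–6 work-up
Reagents that add atoms: none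
Why: Fluoride cleavage of the aryl silyl ether under buffered, non-acidic conditions avoids cyclodehydration of the 2-hydroxy-β-diketone to a flavone and acid cyclisation of the o-prenylphenol to a chroman.

## Compound list

1 | resorcinol | Oc1cccc(O)c1 | starting material
2 | 3-methylbut-2-enoic acid | CC(C)=CC(=O)O | starting material
3 | 7-hydroxy-2,2-dimethylchroman-4-one | CC1(C)CC(=O)c2ccc(O)cc2O1 | intermediate
4 | 2,2-dimethylchroman-7-ol | CC1(C)CCc2ccc(O)cc2O1 | intermediate
5 | 1-(7-hydroxy-2,2-dimethylchroman-6-yl)ethan-1-one | CC(=O)c1cc2c(cc1O)OC(C)(C)CC2 | intermediate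
6 | 1-(7-hydroxy-2,2-dimethyl-2H-chromen-6-yl)ethan-1-one | CC(=O)c1cc2c(cc1O)OC(C)(C)C=C2 | intermediate
7 | 4-bromophenol | Oc1ccc(Br)cc1 | starting material
8 | prenyl bromide (1-bromo-3-methylbut-2-ene) | CC(C)=CCBr | starting material
9 | 4-bromo-2-(3-methylbut-2-en-1-yl)phenol | CC(C)=CCc1cc(Br)ccc1O | intermediate
10 | [4-bromo-2-(3-methylbut-2-en-1-yl)phenoxy](tert-butyl)dimethylsilane | CC(C)=CCc1cc(Br)ccc1O[Si](C)(C)C(C)(C)C | intermediate
11 | 4-[(tert-butyldimethylsilyl)oxy]-3-(3-methylbut-2-en-1-yl)benzoic acid | CC(C)=CCc1cc(C(=O)O)ccc1O[Si](C)(C)C(C)(C)C | intermediate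
12 | 4-[(tert-butyldimethylsilyl)oxy]-3-(3-methylbut-2-en-1-yl)benzoyl chloride | CC(C)=CCc1cc(C(=O)Cl)ccc1O[Si](C)(C)C(C)(C)C | intermediate
13 | 1-{4-[(tert-butyldimethylsilyl)oxy]-3-(3-methylbut-2-en-1-yl)phenyl}-3-(7-hydroxy-2,2-dimethyl-2H-chromen-6-yl)propane-1,3-dione | CC(C)=CCc1cc(C(=O)CC(=O)c2cc3c(cc2O)OC(C)(C)C=C3)ccc1O[Si](C)(C)C(C)(C)C | intermediate
14 | Glyinflanin C | CC(C)=CCc1cc(C(=O)CC(=O)c2cc3c(cc2O)OC(C)(C)C=C3)ccc1O | target

Atom-contributing reagents not numbered above: acetic acid, TBSCl, CO2 and Ghosez reagent.

## Summary

Total steps: 10.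
Longest linear sequence: 6 steps (1–4, 9, 10 or 5–8, 9, 10).

Steps most likely to fail, each with a fallback:

1. **Step 5, ortho C-prenylation of 4-bromophenol.** Risks are O-alkylation, bis-alkylation and chroman formation. Fallback: O-allylate 4-bromophenol, run a thermal aromatic Claisen rearrangement to 2-allyl-4-bromophenol, silylate, then convert allyl to prenyl by olefin cross-metathesis with 2-methyl-2-butene (Grubbs II) to reach 10.

2. **Step 4, DDQ dehydrogenation of the chroman.** Risks are incomplete conversion and over-oxidation of the phenol. Fallback: build the pyran at the chromene oxidation level. Acetylate resorcinol to 2,4-dihydroxyacetophenone, block C3 by iodination, etherify the 4-OH with 3-chloro-3-methylbut-1-yne, run the thermal propargyl Claisen/electrocyclisation (forced to C5, giving the linear chromene), then remove iodine reductively to give 6.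

3. **Step 9, dianion C-aroylation.** Risks are competing O-acylation, bis-acylation and consumption of the acid chloride by LiHMDS. Fallback: classical two-stage Baker–Venkataraman. Isolate the O-aroyl ester of 6 (12, pyridine/DMAP), then induce the intramolecular 1,3-acyl shift with KOtBu/THF or KOH/pyridine; if the silyl group is lost in that step, the target is obtained directly.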